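**Plan**

- Retrosynthesis: the phenols are unmasked last. The enol sulfate is cut at O–S and C–O back to a (Z)-alkenyl iodide. The iodide is cut at the C(sp3)–C(sp2) bond beside the enol carbon (syn-carbocupration of an aryl-octenyne by a bicyclic alkylcopper). The arene fragment is cut at ArCH2–CH= (alkenylalane plus benzyl chloride). The bicycle is cut in ring B at C7=C8 and C9–C10.
- Forward: ring A is bought as 2,4,4-trimethylcyclohexenone. Ring B is annulated onto it in step 5. The chain is joined in step 16, sulfated in step 17 and desilylated in step 18.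
- Enabling feature: in ring B the alkene carbon C8 carries a one-carbon branch (C12), and its neighbour C9 is bonded to the quaternary fusion carbon C10, which is 1,4 to C7 through C5–C6. With C12 raised to an aldehyde, ring B is the condensation product of an enal (C12–C8=C9), a tertiary C10 radical and a C7 aldehyde. The C10 radical is available from the C1=C10 alkene of ring A.
- Stereochemistry: CBS reduction sets the C1 carbinol, and a Johnson–Claisen shift relays it to C5. C5 is then expected to control C10 and C9 in step 5; this is the least secure relay in the route and has a fallback. The E-alkene comes from syn-methylalumination. The Z-enol sulfate comes from syn-carbocupration, with retention through I, Li and O.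

Key step: step 5

Numbering: drimane numbering is used for all atoms, also in the monocyclic precursors (ring A = C1–C5, C10; C4 carries the gem-dimethyl group; C12 sits on C8 and C11 on C9). "Drim-7-ene" compounds have 5α-H, 9α-H, 10β-CH3 (5S,10S), with C11 cis to the angular methyl.

Remark: the target is drawn as the free hydrogen sulfate; it is assumed that the sulfate salt from the last step is converted by a brief cold proton exchange, and that the compound is otherwise handled as its sodium salt.

**Step 1**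
Reactants: 1 2,4,4-trimethylcyclohex-2-en-1-one
Product: 2 (R)-2,4,4-trimethylcyclohex-2-en-1-ol
Conditions: (S)-Me-CBS (10 mol%), BH3·SMe2, THF, −20 °C; MeOH
Reagents that add atoms: none
Why: Corey–Bakshi–Shibata reduction, in which the oxazaborolidine treats the 2-methylalkenyl arm as the large group and delivers hydride to one carbonyl face, should set the C1 carbinol as (R), the only stereocentre of the route made by catalysis.

**Step 2**
Reactants: 2 (R)-2,4,4-trimethylcyclohex-2-en-1-ol
Product: 4 ethyl 2-[(1S)-2,6,6-trimethylcyclohex-2-en-1-yl]acetate, via mixed ketene acetal 3 (not isolated)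
Conditions: MeC(OEt)3 (6 eq), EtCO2H (5 mol%), xylene, 140 °C, EtOH distilled off
Reagents that add atoms: triethyl orthoacetate CCOC(C)(OCC)OCC
Why: In this Johnson–Claisen rearrangement the [3,3] shift of 3 is suprafacial across the cyclohexene, so the new C5–C6 bond should form on the face that carried the C1 oxygen, which relays the carbinol configuration to C5 and moves the alkene to C1=C10.

**Step 3**
Reactants: 4 ethyl 2-[(1S)-2,6,6-trimethylcyclohex-2-en-1-yl]acetate
Product: 5 2-[(1S)-2,6,6-trimethylcyclohex-2-en-1-yl]acetaldehyde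
Conditions: DIBAL-H (1.05 eq), CH2Cl2, −78 °C; Rochelle salt
Reagents that add atoms: none
Why: Partial ester reduction with DIBAL-H at −78 °C stops at the aluminium hemiacetal and should give the C7 aldehyde on work-up, the C5 centre being β to the carbonyl and therefore not epimerisable.

**Step 4**
Reactants: 6 3-[(tert-butyldimethylsilyl)oxy]propanal
Product: 7 (E)-5-[(tert-butyldimethylsilyl)oxy]pent-2-enal
Conditions: Ph3P=CHCHO, toluene, 80 °C
Reagents that add atoms: (triphenylphosphoranylidene)acetaldehyde O=CC=P(c1ccccc1)(c1ccccc1)c1ccccc1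
Why: A Wittig reaction with the stabilised formyl ylide should give the (E)-enal that carries C12, C8, C9, C11 and the protected chain carbon.

**Step 5**
Reactants: 5 2-[(1S)-2,6,6-trimethylcyclohex-2-en-1-yl]acetaldehyde, 7 (E)-5-[(tert-butyldimethylsilyl)oxy]pent-2-enal
Product: 10 11-[(tert-butyldimethylsilyloxy)methyl]drim-7-en-12-al, via aldol 8 (not isolated), via mesylate 9 (not isolated)
Conditions: Fe(acac)3 (30 mol%), PhSiH3 (2.5 eq), 7 (3 eq), EtOH/(CH2OH)2 5:1, 0 → 23 °C; concentrate; MsCl, Et3N, CH2Cl2, 0 → 23 °C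
Reagents that add atoms: none
Why: An iron hydride from Fe(acac)3 and PhSiH3 should transfer H• to C1 of the electron-rich ring alkene of 5 to give the tertiary C10 radical, which adds to the β-carbon of 7 (C9–C10 bond); the α-formyl radical is then reduced to an iron enolate at C8 (radical–polar crossover) that attacks the C7 aldehyde (C7–C8 bond) to give aldol 8, and mesylation with E1cB elimination in the same flask turns that bond into the conjugated C7=C8 double bond of 10. The closest known reaction type is the hydrogen-atom-transfer-initiated Giese addition/aldol annulation of alkenyl aldehydes or ketones with enals and enones. Ring B closes in the aldol event by a 6-(enolexo)-exo-trig addition. C10 should be controlled by C5: axial approach to the radical is blocked on either chair by the syn-axial C4 methyl, and of the two equatorial approaches only the one on the chair with an equatorial C5 side chain is flanked by axial hydrogens, which puts C9 trans to C6 and the C10 methyl axial (trans-decalin). C9 is set in the same addition by the staggered transition state that puts the small radical substituent (CH3) over the acceptor chain and the bulky C5 arm next to the acceptor hydrogen, which places C11 cis to the C10 methyl, while the C7 and C8 centres are erased on dehydration. The step needs hydrogen-atom transfer to the ring alkene and not to the enal, conjugate addition faster than reduction of the radical, and aldolisation through the C8 enolate only; the polarity match, the excess of electrophilic 7 and the regiospecific formation of the enolate at C8 by electron transfer should secure these, and the activating C12 aldehyde is removed in steps 6 and 7.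

**Step 6**
Reactants: 10 11-[(tert-butyldimethylsilyloxy)methyl]drim-7-en-12-al
Product: 11 11-[(tert-butyldimethylsilyloxy)methyl]drim-7-en-12-ol
Conditions: NaBH4, CeCl3·7H2O, MeOH, 0 °C
Reagents that add atoms: none
Why: Luche reduction should give clean 1,2-reduction of the hindered enal to the primary allylic alcohol without touching the C7=C8 bond.

**Step 7**
Reactants: 11 11-[(tert-butyldimethylsilyloxy)methyl]drim-7-en-12-ol
Product: 13 11-[(tert-butyldimethylsilyloxy)methyl]drim-7-ene, via allylic sulfate 12 (not isolated)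
Conditions: SO3·pyridine, THF, 0 °C; LiAlH4, 0 → 23 °C
Reagents that add atoms: none
Why: Deoxygenation of a primary allylic alcohol through its sulfate monoester, with SN2 hydride displacement at C12, should convert the helper oxygen into the C8 methyl and leave the alkene at C7=C8.

**Step 8**
Reactants: 13 11-[(tert-butyldimethylsilyloxy)methyl]drim-7-ene
Product: 14 (drim-7-en-11-yl)methanol
Conditions: TBAF, THF, 23 °C
Reagents that add atoms: none
Why: Fluoride-induced desilylation should free the primary alcohol without affecting the trisubstituted alkene.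

**Step 9**
Reactants: 14 (drim-7-en-11-yl)methanol
Product: 15 11-(bromomethyl)drim-7-ene
Conditions: CBr4, PPh3, CH2Cl2, 0 °C
Reagents that add atoms: carbon tetrabromide BrC(Br)(Br)Br
Why: The Appel reaction should convert the unhindered primary alcohol into the bromide under neutral conditions that do not isomerise the C7=C8 bond.

**Step 10**
Reactants: 16 hepta-1,6-diyne
Product: 17 (hepta-1,6-diyn-1-yl)trimethylsilane
Conditions: n-BuLi (0.9 eq), THF, −78 °C; TMSCl; excess 16 recovered
Reagents that add atoms: chlorotrimethylsilane C[Si](C)(C)Cl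
Why: Monolithiation and silylation of the symmetrical diyne should give the mono-protected diyne (statistical, with recovery of 16) so that only one alkyne reacts in step 14.

**Step 11**
Reactants: 18 2,5-dihydroxybenzaldehyde
Product: 19 2,5-bis[(triisopropylsilyl)oxy]benzaldehyde
Conditions: TIPSOTf (2.3 eq), 2,6-lutidine, CH2Cl2, 0 °C
Reagents that add atoms: triisopropylsilyl trifluoromethanesulfonate CC(C)[Si](OS(=O)(=O)C(F)(F)F)(C(C)C)C(C)C
Why: Silylation with the triflate should protect both phenols, including the hydrogen-bonded ortho one, as base- and organometal-stable ethers that fluoride removes at the end.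

**Step 12**
Reactants: 19 2,5-bis[(triisopropylsilyl)oxy]benzaldehyde
Product: 20 {2,5-bis[(triisopropylsilyl)oxy]phenyl}methanol
Conditions: NaBH4, EtOH/THF, 0 °C
Reagents that add atoms: none
Why: Borohydride reduction of the aryl aldehyde should give the benzylic alcohol, the bulky silyl groups resisting O-to-O migration.

**Step 13**
Reactants: 20 {2,5-bis[(triisopropylsilyl)oxy]phenyl}methanol
Product: 21 2-(chloromethyl)-1,4-bis[(triisopropylsilyl)oxy]benzene
Conditions: PPh3, NCS, THF, 0 → 23 °C
Reagents that add atoms: N-chlorosuccinimide O=C1CCC(=O)N1Cl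
Why: Appel-type chlorination through the alkoxyphosphonium salt should give the benzylic chloride under acid-free conditions that keep the aryl silyl ethers.

**Step 14**
Reactants: 17 (hepta-1,6-diyn-1-yl)trimethylsilane, 21 2-(chloromethyl)-1,4-bis[(triisopropylsilyl)oxy]benzene
Product: 23 (E)-{8-[2,5-bis(triisopropylsilyloxy)phenyl]-6-methyloct-6-en-1-yn-1-yl}trimethylsilane, via alkenylalane 22 (not isolated)
Conditions: Me3Al (2 eq), Cp2ZrCl2 (20 mol%), CH2Cl2, 0 → 23 °C; volatiles removed; 21, Ni(PPh3)2Cl2 (5 mol%)/n-BuLi (10 mol%), THF, 23 °C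
Reagents that add atoms: trimethylaluminium C[Al](C)C
Why: Negishi zirconium-catalysed carboalumination adds CH3 and Al syn across the terminal alkyne only, and nickel(0)-catalysed coupling of the alkenylalane with the benzylic chloride proceeds with retention, so the (E)-trisubstituted alkene should be set.

**Step 15**
Reactants: 23 (E)-{8-[2,5-bis(triisopropylsilyloxy)phenyl]-6-methyloct-6-en-1-yn-1-yl}trimethylsilane
Product: 24 (E)-2-(3-methyloct-2-en-7-yn-1-yl)-1,4-bis[(triisopropylsilyl)oxy]benzene
Conditions: K2CO3, MeOH/THF, 0 → 23 °C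
Reagents that add atoms: none
Why: Methanolysis should cleave the alkynyl C–Si bond much faster than the hindered aryl silyl ethers and free the terminal alkyne.

**Step 16**
Reactants: 15 11-(bromomethyl)drim-7-ene, 24 (E)-2-(3-methyloct-2-en-7-yn-1-yl)-1,4-bis[(triisopropylsilyl)oxy]benzene
Product: 28 (1Z,6E)-2-[(drim-7-en-11-yl)methyl]-1-iodo-6-methyl-8-[2,5-bis(triisopropylsilyloxy)phenyl]octa-1,6-diene, via Grignard reagent 25 (not isolated), via alkylcopper 26 (not isolated), via alkenylcopper 27 (not isolated)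
Conditions: Mg, Et2O, reflux; CuBr·SMe2, Et2O/Me2S, −45 °C; 24 (1.2 eq), −25 °C, 16 h; I2, THF, −50 → 0 °C
Reagents that add atoms: iodine II
Why: Normant carbocupration adds the alkyl group to the internal alkyne carbon and copper to the terminal one in a syn fashion, and iodinolysis retains configuration, so the iodine should end cis to the decalin-bearing arm (Z).

**Step 17**
Reactants: 28 (1Z,6E)-2-[(drim-7-en-11-yl)methyl]-1-iodo-6-methyl-8-[2,5-bis(triisopropylsilyloxy)phenyl]octa-1,6-diene
Product: 31 (1Z,6E)-2-[(drim-7-en-11-yl)methyl]-6-methyl-8-[2,5-bis(triisopropylsilyloxy)phenyl]octa-1,6-dien-1-yl hydrogen sulfate, via alkenyllithium 29 (not isolated), via lithium enolate 30 (not isolated)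
Conditions: t-BuLi (2.1 eq), Et2O, −78 °C; LiOOt-Bu (from t-BuOOH, n-BuLi, THF, −78 °C), −78 → −20 °C; SO3·NMe3 (4 eq), DMF, −20 → 23 °C; aq NaHCO3
Reagents that add atoms: lithium tert-butyl peroxide CC(C)(C)OO[Li]; sulfur trioxide–trimethylamine C[N+](C)(C)S(=O)(=O)[O-]
Why: Iodine–lithium exchange and electrophilic oxygen transfer from the lithium peroxide (oxenoid oxidation) both retain alkene geometry, and O-sulfation of the resulting aldehyde enolate by the sulfur trioxide–amine complex should fix that geometry as the (Z)-enol sulfate.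

**Step 18**
Reactants: 31 (1Z,6E)-2-[(drim-7-en-11-yl)methyl]-6-methyl-8-[2,5-bis(triisopropylsilyloxy)phenyl]octa-1,6-dien-1-yl hydrogen sulfate
Product: 32 (1Z,6E)-8-(2,5-dihydroxyphenyl)-2-[(drim-7-en-11-yl)methyl]-6-methylocta-1,6-dien-1-yl hydrogen sulfate
Conditions: TBAF (2.5 eq), degassed THF, 0 °C; cold cation exchange (H+ form)
Reagents that add atoms: none
Why: Fluoride should cleave both aryl silyl ethers while the enol sulfate anion is inert to fluoride and mild base, and exclusion of air protects the hydroquinone.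

**Compound list**

1 | 2,4,4-trimethylcyclohex-2-en-1-one | CC1=CC(C)(C)CCC1=O | starting material
2 | (R)-2,4,4-trimethylcyclohex-2-en-1-ol | O[C@@H]1CCC(C)(C)C=C1C | intermediate
3 | 1-ethoxyvinyl ether of 2 (mixed ketene acetal) | C=C(OCC)O[C@@H]1CCC(C)(C)C=C1C | intermediate
4 | ethyl 2-[(1S)-2,6,6-trimethylcyclohex-2-en-1-yl]acetate | CCOC(=O)C[C@H]1C(C)(C)CCC=C1C | intermediate
5 | 2-[(1S)-2,6,6-trimethylcyclohex-2-en-1-yl]acetaldehyde | O=CC[C@H]1C(C)(C)CCC=C1C | intermediate
6 | 3-[(tert-butyldimethylsilyl)oxy]propanal | O=CCCO[Si](C)(C)C(C)(C)C | starting material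
7 | (E)-5-[(tert-butyldimethylsilyl)oxy]pent-2-enal | O=C/C=C/CCO[Si](C)(C)C(C)(C)C | intermediate
8 | 7-hydroxy-11-[(tert-butyldimethylsilyloxy)methyl]driman-12-al (aldol; mixture at C7 and C8) | O=CC1C(O)C[C@H]2C(C)(C)CCC[C@]2(C)[C@H]1CCO[Si](C)(C)C(C)(C)C | intermediate
9 | 7-O-mesylate of 8 (mixture at C7 and C8) | O=CC1C(OS(C)(=O)=O)C[C@H]2C(C)(C)CCC[C@]2(C)[C@H]1CCO[Si](C)(C)C(C)(C)C | intermediate
10 | 11-[(tert-butyldimethylsilyloxy)methyl]drim-7-en-12-al | O=CC1=CC[C@H]2C(C)(C)CCC[C@]2(C)[C@H]1CCO[Si](C)(C)C(C)(C)C | intermediate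
11 | 11-[(tert-butyldimethylsilyloxy)methyl]drim-7-en-12-ol | OCC1=CC[C@H]2C(C)(C)CCC[C@]2(C)[C@H]1CCO[Si](C)(C)C(C)(C)C | intermediate
12 | 11-[(tert-butyldimethylsilyloxy)methyl]drim-7-en-12-yl hydrogen sulfate | OS(=O)(=O)OCC1=CC[C@H]2C(C)(C)CCC[C@]2(C)[C@H]1CCO[Si](C)(C)C(C)(C)C | intermediate
13 | 11-[(tert-butyldimethylsilyloxy)methyl]drim-7-ene (5S,9S,10S) | CC1=CC[C@H]2C(C)(C)CCC[C@]2(C)[C@H]1CCO[Si](C)(C)C(C)(C)C | intermediate
14 | (drim-7-en-11-yl)methanol (5S,9S,10S) | CC1=CC[C@H]2C(C)(C)CCC[C@]2(C)[C@H]1CCO | intermediate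
15 | 11-(bromomethyl)drim-7-ene (5S,9S,10S) | CC1=CC[C@H]2C(C)(C)CCC[C@]2(C)[C@H]1CCBr | intermediate
16 | hepta-1,6-diyne | C#CCCCC#C | starting material
17 | (hepta-1,6-diyn-1-yl)trimethylsilane | C[Si](C)(C)C#CCCCC#C | intermediate
18 | 2,5-dihydroxybenzaldehyde | O=Cc1cc(O)ccc1O | starting material
19 | 2,5-bis[(triisopropylsilyl)oxy]benzaldehyde | O=Cc1cc(O[Si](C(C)C)(C(C)C)C(C)C)ccc1O[Si](C(C)C)(C(C)C)C(C)C | intermediate
20 | {2,5-bis[(triisopropylsilyl)oxy]phenyl}methanol | OCc1cc(O[Si](C(C)C)(C(C)C)C(C)C)ccc1O[Si](C(C)C)(C(C)C)C(C)C | intermediate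
21 | 2-(chloromethyl)-1,4-bis[(triisopropylsilyl)oxy]benzene | ClCc1cc(O[Si](C(C)C)(C(C)C)C(C)C)ccc1O[Si](C(C)C)(C(C)C)C(C)C | intermediate
22 | (E)-dimethyl[2-methyl-7-(trimethylsilyl)hept-1-en-6-yn-1-yl]alumane | C[Al](C)/C=C(\C)CCCC#C[Si](C)(C)C | intermediate
23 | (E)-{8-[2,5-bis(triisopropylsilyloxy)phenyl]-6-methyloct-6-en-1-yn-1-yl}trimethylsilane | C[Si](C)(C)C#CCCC/C(C)=C/Cc1cc(O[Si](C(C)C)(C(C)C)C(C)C)ccc1O[Si](C(C)C)(C(C)C)C(C)C | intermediate
24 | (E)-2-(3-methyloct-2-en-7-yn-1-yl)-1,4-bis[(triisopropylsilyl)oxy]benzene | C#CCCC/C(C)=C/Cc1cc(O[Si](C(C)C)(C(C)C)C(C)C)ccc1O[Si](C(C)C)(C(C)C)C(C)C | intermediate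
25 | [(drim-7-en-11-yl)methyl]magnesium bromide | CC1=CC[C@H]2C(C)(C)CCC[C@]2(C)[C@H]1CC[Mg]Br | intermediate
26 | [(drim-7-en-11-yl)methyl]copper (MgBr2 complex) | CC1=CC[C@H]2C(C)(C)CCC[C@]2(C)[C@H]1CC[Cu] | intermediate
27 | alkenylcopper from syn-addition of 26 to 24 (Cu cis to the decalin arm) | CC1=CC[C@H]2C(C)(C)CCC[C@]2(C)[C@H]1CC/C(=C\[Cu])CCC/C(C)=C/Cc1cc(O[Si](C(C)C)(C(C)C)C(C)C)ccc1O[Si](C(C)C)(C(C)C)C(C)C | intermediate
28 | (1Z,6E)-2-[(drim-7-en-11-yl)methyl]-1-iodo-6-methyl-8-[2,5-bis(triisopropylsilyloxy)phenyl]octa-1,6-diene | CC1=CC[C@H]2C(C)(C)CCC[C@]2(C)[C@H]1CC/C(=C\I)CCC/C(C)=C/Cc1cc(O[Si](C(C)C)(C(C)C)C(C)C)ccc1O[Si](C(C)C)(C(C)C)C(C)C | intermediate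
29 | alkenyllithium from 28 (Li cis to the decalin arm) | CC1=CC[C@H]2C(C)(C)CCC[C@]2(C)[C@H]1CC/C(=C\[Li])CCC/C(C)=C/Cc1cc(O[Si](C(C)C)(C(C)C)C(C)C)ccc1O[Si](C(C)C)(C(C)C)C(C)C | intermediate
30 | (Z)-lithium enolate (OLi cis to the decalin arm) | CC1=CC[C@H]2C(C)(C)CCC[C@]2(C)[C@H]1CC/C(=C\O[Li])CCC/C(C)=C/Cc1cc(O[Si](C(C)C)(C(C)C)C(C)C)ccc1O[Si](C(C)C)(C(C)C)C(C)C | intermediate
31 | (1Z,6E)-2-[(drim-7-en-11-yl)methyl]-6-methyl-8-[2,5-bis(triisopropylsilyloxy)phenyl]octa-1,6-dien-1-yl hydrogen sulfate (handled as sodium salt) | CC1=CC[C@H]2C(C)(C)CCC[C@]2(C)[C@H]1CC/C(=C\OS(=O)(=O)O)CCC/C(C)=C/Cc1cc(O[Si](C(C)C)(C(C)C)C(C)C)ccc1O[Si](C(C)C)(C(C)C)C(C)C | intermediate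
32 | (1Z,6E)-8-(2,5-dihydroxyphenyl)-2-[(drim-7-en-11-yl)methyl]-6-methylocta-1,6-dien-1-yl hydrogen sulfate (5S,9S,10S) | CC1=CC[C@H]2C(C)(C)CCC[C@]2(C)[C@H]1CC/C(=C\OS(=O)(=O)O)CCC/C(C)=C/Cc1cc(O)ccc1O | target

**Totals**

Total step count: 18. Longest linear sequence: 11 steps (steps 1, 2, 3, 5, 6, 7, 8, 9, 16, 17, 18).

**Steps most likely to fail**

1. Step 5. The enal may approach the wrong face of the C10 radical (cis-fused isomer), the radical may add to the wrong face of the enal (C9 epimer), or the radical may be reduced before it is trapped; the facial arguments given are qualitative.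
   - The fallback sets out from 5 and comes back at 14. It makes C7–C8 first and closes C9–C10 by an intramolecular cation–olefin cyclisation through a chair, the classical entry to trans-fused 9β-substituted drim-7-enes.
   - 5 is reduced with NaBH4 to 2-[(1S)-2,6,6-trimethylcyclohex-2-en-1-yl]ethanol F1.
   - F1 is converted with I2, PPh3 and imidazole into (6S)-6-(2-iodoethyl)-1,5,5-trimethylcyclohex-1-ene F2.
   - F2 is alkylated with lithium acetylide–ethylenediamine in DMSO to (6S)-6-(but-3-yn-1-yl)-1,5,5-trimethylcyclohex-1-ene F3.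
   - Zirconium-catalysed methylalumination of F3 gives (E)-dimethyl{2-methyl-4-[(1S)-2,6,6-trimethylcyclohex-2-en-1-yl]but-1-en-1-yl}alumane F4.
   - F4, as its ate complex with n-BuLi, opens oxirane to (E)-4-methyl-6-[(1S)-2,6,6-trimethylcyclohex-2-en-1-yl]hex-3-en-1-ol F5.
   - F5 is acetylated (Ac2O, pyridine) to (E)-4-methyl-6-[(1S)-2,6,6-trimethylcyclohex-2-en-1-yl]hex-3-en-1-yl acetate F6, so that the oxygen cannot capture the C8 cation.
   - F6 is cyclised with chlorosulfonic acid in 2-nitropropane at −78 °C to (drim-7-en-11-yl)methyl acetate F7; the (E)-alkene places C11 equatorial and the C8 cation loses H7.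
   - Methanolysis of F7 (K2CO3, MeOH) gives 14.

2. Step 17. The enolate may be protonated or attacked at carbon instead of oxygen, and tert-butoxide may consume the sulfating agent.
   - The fallback sets out from 30 and comes back at 31. It installs the sulfate in protected, neutral form.
   - 30 is trapped with 1,2-dimethyl-3-[(2,2,2-trichloroethoxy)sulfonyl]imidazolium triflate to give (1Z,6E)-2-[(drim-7-en-11-yl)methyl]-6-methyl-8-[2,5-bis(triisopropylsilyloxy)phenyl]octa-1,6-dien-1-yl 2,2,2-trichloroethyl sulfate F8, which can be chromatographed.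
   - Zinc dust and ammonium formate in methanol then remove the trichloroethyl group by reductive β-elimination and give 31.

3. Step 16. The hindered alkylcopper may add slowly to the alkyne and decompose thermally, and the alkyne C–H may be metalated.
   - The fallback sets out from 15 and 24 and comes back at 28. It replaces the stoichiometric organocopper by a copper-catalysed three-component alkylboration.
   - 15 is converted with NaI in acetone into 11-(iodomethyl)drim-7-ene F9.
   - F9, 24 and B2pin2 with CuCl/Xantphos and KOt-Bu in THF should give, by syn borylcupration and alkylation with retention, the (1Z,6E)-alkenyl pinacolboronate F10, with boron on the terminal carbon cis to the decalin arm.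
   - Iodination of the boronate ate complex (NaOH, I2), with retention, gives 28.

**Further compounds**

F1 | step 5 | 2-[(1S)-2,6,6-trimethylcyclohex-2-en-1-yl]ethanol | OCC[C@H]1C(C)(C)CCC=C1C
F2 | step 5 | (6S)-6-(2-iodoethyl)-1,5,5-trimethylcyclohex-1-ene | ICC[C@H]1C(C)(C)CCC=C1C
F3 | step 5 | (6S)-6-(but-3-yn-1-yl)-1,5,5-trimethylcyclohex-1-ene | C#CCC[C@H]1C(C)(C)CCC=C1C
F4 | step 5 | (E)-dimethyl{2-methyl-4-[(1S)-2,6,6-trimethylcyclohex-2-en-1-yl]but-1-en-1-yl}alumane | C[Al](C)/C=C(\C)CC[C@H]1C(C)(C)CCC=C1C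
F5 | step 5 | (E)-4-methyl-6-[(1S)-2,6,6-trimethylcyclohex-2-en-1-yl]hex-3-en-1-ol | OCC/C=C(\C)CC[C@H]1C(C)(C)CCC=C1C
F6 | step 5 | (E)-4-methyl-6-[(1S)-2,6,6-trimethylcyclohex-2-en-1-yl]hex-3-en-1-yl acetate | CC(=O)OCC/C=C(\C)CC[C@H]1C(C)(C)CCC=C1C
F7 | step 5 | (drim-7-en-11-yl)methyl acetate | CC1=CC[C@H]2C(C)(C)CCC[C@]2(C)[C@H]1CCOC(C)=O
F8 | step 17 | (1Z,6E)-2-[(drim-7-en-11-yl)methyl]-6-methyl-8-[2,5-bis(triisopropylsilyloxy)phenyl]octa-1,6-dien-1-yl 2,2,2-trichloroethyl sulfate | CC1=CC[C@H]2C(C)(C)CCC[C@]2(C)[C@H]1CC/C(=C\OS(=O)(=O)OCC(Cl)(Cl)Cl)CCC/C(C)=C/Cc1cc(O[Si](C(C)C)(C(C)C)C(C)C)ccc1O[Si](C(C)C)(C(C)C)C(C)C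
F9 | step 16 | 11-(iodomethyl)drim-7-ene | CC1=CC[C@H]2C(C)(C)CCC[C@]2(C)[C@H]1CCI
F10 | step 16 | 2-{(1Z,6E)-2-[(drim-7-en-11-yl)methyl]-6-methyl-8-[2,5-bis(triisopropylsilyloxy)phenyl]octa-1,6-dien-1-yl}-4,4,5,5-tetramethyl-1,3,2-dioxaborolane | CC1=CC[C@H]2C(C)(C)CCC[C@]2(C)[C@H]1CC/C(=C\B1OC(C)(C)C(C)(C)O1)CCC/C(C)=C/Cc1cc(O[Si](C(C)C)(C(C)C)C(C)C)ccc1O[Si](C(C)C)(C(C)C)C(C)C
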